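## Analysis of the target

Compound 15 is a flavonol. Ring A (C4a to C8a, hydroxyls on C5 and C7) is fused to the γ-pyranone ring C (O1, C2, C3, C4); ring B, a 4-methoxyphenyl group, sits on C2, and O3 carries a sulfate monoester. The molecule has no stereocentre, so any stereocentre that appears on the way only has to be removable. The sensitive group is the O3 sulfate: it is an enol-type aryl sulfate that hydrolyses under acid and turns every intermediate carrying it into a polar salt, so it must come in late. The C7 hydroxyl (the more acidic one) and the C5 hydroxyl (chelated to the C4 carbonyl) would compete with O3 for any sulfating agent. The difficulty is therefore less the skeleton than telling three hydroxyls and one methyl ether apart, and finding a final deprotection that leaves the sulfate in place. Seen from O1, ring A is a 3,5-dioxygenated aryl ether whose two ortho carbons (the later C4a and C8) are equivalent and strongly nucleophilic. The strategy rests on this: a three-carbon alkyne unit C2–C3–C4 attached to O1 can close onto C4a without any regiochemical choice, giving ring C as a 2H-chromene. Its isolated C3=C4 double bond then takes up both missing oxygens, and O3 emerges as the only free hydroxyl.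

## Retrosynthetic reasoning

The last bonds touched are the two benzyl–oxygen bonds on O5 and O7. Target 15 is traced back, through its sodium salt 14, to the benzylated sodium sulfate 13. Benzyl ethers leave under neutral hydrogenolysis, which an aryl sulfate salt, the 4'-methyl ether and the pyranone all tolerate. The sulfate then meets acid only once, in a cold protonation at the very end.

Compound 13 is cut at the O3–S bond, giving flavonol 11 (the pyridinium salt 12 is the first-formed sulfate). In 11 the O3 hydroxyl is the only free hydroxyl, so site selectivity comes from the protecting-group pattern and not from reagent control. The forward step has to sulfate a hindered, enolic hydroxyl.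

Flavonol 11 is the stable enol of the 3,4-dione 10, so no skeletal bond is cut here; the oxidation level of C3 and C4 is lowered to that of the 3,4-diol 9. This lets ring C be assembled at the alkene level and aromatized late. The forward oxidation must convert both carbinols without cleaving the C3–C4 bond; enolization through C2–H then erases every stereocentre.

Diol 9 is cut at both C–O bonds on C3 and C4, leading to the 2H-chromene 8. Because its C3=C4 bond is isolated from ring B and carries no other substituent, one syn-dihydroxylation delivers both oxygens with no regiochemical question.

The key disconnection is C4–C4a of chromene 8, which opens ring C to the aryl propargyl ether 7. The cut is made here because C4a is the natural nucleophile of ring A and C4 is the terminus of an alkyne that a π-acid can activate. Cutting O1–C2 or O1–C8a instead would demand an ortho acyl or halogen group on ring A and would break its symmetry. The forward reaction has to be a 6-endo hydroarylation that outruns 5-exo closure and ionization of the C2–O1 bond.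

Ether 7 is cut at O1–C2 into the propargylic acetate 5 and the phenol 6. The propargylic carbon is the electrophile and the phenol oxygen the nucleophile. The forward reaction has to alkylate on oxygen, not on the electron-rich ring carbons, at a secondary and easily ionized centre; copper-catalysed propargylic substitution of a terminal alkyne does this.

Acetate 5 comes from alcohol 4 by acylation. Alcohol 4 is cut at the C2–C3 bond into aldehyde 1 and the acetylide reagent 2, with the magnesium alkoxide 3 as the first-formed adduct. All three building blocks (1, 2, 6) are purchased, and 6 already holds ring A with its oxygens differentiated.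

## Alternatives that were turned down

Alternative 1: Ring A is unravelled at C4a–C8a (the same bond as C4a–C5 by symmetry) to the open-chain cinnamoyl triketo ester A1. In the forward key step a magnesium alkoxide base enolizes A1, the C6 methylene attacks the ester carbon C1 in an intramolecular Claisen condensation, and aromatization gives chalcone A2. Alkaline peroxide oxidation (Algar–Flynn–Oyamada) would then give kaempferide A3.
- For it: it mirrors the biosynthesis, builds ring A with all three oxygens from an acyclic chain, and A2 is only one oxidative cyclization away from the flavonol.
- Against it: A1 is a sensitive polycarbonyl chain that needs several polyanion acylations. Its folding is ambiguous, since aldol closure of C2 onto C7 and lactonization to a 4-hydroxy-2-pyranone compete with the C6-to-C1 Claisen mode. A chalcone with hydroxyls on both ortho positions of the acyl ring tends to close the five-membered benzofuranone ring on oxidative cyclization rather than ring C. A3 has three free hydroxyls, with the C7 hydroxyl more reactive than O3, so protection steps return before sulfation.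
- Comparison: Alternative 1 is stronger in biogenetic logic and needs no late adjustment of skeleton oxidation level. The chosen route buys ring A intact and symmetric, and delivers 11 with O3 as the only free hydroxyl.

Alternative 2: Ring C is cut at C4–C4a and O1–C2, leading to phloroglucinol A4 and the α-benzyloxy β-keto ester A5. In the forward key step the two are heated without catalyst (Mentzer condensation); ring A is acylated at carbon by the ester, the neighbouring hydroxyl condenses with the aryl ketone, and the 3-benzyloxy flavone A6 results.
- For it: this is the shortest way to the complete flavonol skeleton, with the C3 oxygen in place from the start. On step count to the core it is stronger than the chosen route.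
- Against it: the condensation needs very high temperature, at which the α-benzyloxy keto ester is at risk, and condensation in the opposite sense (coumarin formation) competes. Above all, the protecting-group pattern in A6 is inverted: O3 is benzylated and O5 and O7 are free, whereas sulfation needs O3 free and O5 and O7 masked. A protecting-group exchange follows (mask the chelated, sluggish C5 hydroxyl and the C7 hydroxyl with a non-benzyl group, hydrogenolyse, sulfate, unmask without losing the sulfate), and A5 itself takes two or three steps.
- Comparison: the overall length becomes similar. The chosen route trades the hot condensation and the exchange of protecting groups for one mild catalytic ring closure and two oxidations, and reaches 11 with exactly the pattern needed.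

Alternative 3: Ring C is cut at O1–C8a, C4–C4a and O1–C2, leading to the arylpropiolic acid A7 and the silyl aryl triflate A8. In the forward key step a fluoride source releases the aryne from A8, the carboxylate oxygen of A7 adds at C8a, the aryl anion at C4a takes the acyl carbon (a formal insertion into the C–O bond), and the resulting phenoxide ynone closes to flavone A9.
- For it: it is convergent and reaches ring C directly at the C4 ketone level. The regiochemistry also fits the aryne, since the nucleophile adds meta to the C5 alkoxy group and leaves the anion ortho to it, at C4a. On convergence it is stronger than the chosen route.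
- Against it: A8 needs several steps from phenol 6 (ortho functionalization, silylation, triflation). O-arylation without acyl transfer and five-membered closure of the ynone compete. A9 lacks the C3 oxygen, so a late C3–H oxidation of an electron-rich flavone is needed before 11 is reached.
- Comparison: the chosen route uses phenol 6 as it is and introduces O3 and O4 together on an isolated alkene, at the price of carrying ring C through a low oxidation level.

Key step: step 4

Assumption: the target is taken as the free hydrogen sulfate as drawn; because aryl hydrogen sulfates hydrolyse readily in the acid form, the sulfate is carried as its sodium salt (13, 14) and protonated only in the last operation.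

## Route

Step 1
Reactants: 1 4-methoxybenzaldehyde; 2 ethynylmagnesium bromide
Product: 4 1-(4-methoxyphenyl)prop-2-yn-1-ol (racemic), via bromomagnesium propargylic alkoxide 3 (not isolated)
Conditions: THF, 0 °C → rt; then sat. aq. NH4Cl
Reagents that add atoms: none
Why: Grignard addition of an acetylide to a non-enolizable aromatic aldehyde should be clean; the new C2 stereocentre forms racemic, which is acceptable because it is erased by enolization in step 6.

Step 2
Reactants: 4 1-(4-methoxyphenyl)prop-2-yn-1-ol (racemic)
Product: 5 1-(4-methoxyphenyl)prop-2-yn-1-yl acetate (racemic)
Conditions: Ac2O, Et3N, DMAP (cat.), CH2Cl2, 0 °C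
Reagents that add atoms: acetic anhydride, CC(=O)OC(C)=O
Why: DMAP-catalysed acylation of a secondary alcohol; the basic medium avoids ionization of the 4-methoxybenzylic position, and the acetate is the leaving group required for the copper-catalysed substitution.

Step 3
Reactants: 5 1-(4-methoxyphenyl)prop-2-yn-1-yl acetate (racemic); 6 3,5-bis(benzyloxy)phenol
Product: 7 1-{1-[3,5-bis(benzyloxy)phenoxy]prop-2-yn-1-yl}-4-methoxybenzene (racemic)
Conditions: Cu(MeCN)4PF6 (5 mol %), iPr2NEt, MeCN, −20 → 0 °C
Reagents that add atoms: none
Why: Copper-catalysed propargylic etherification of a terminal propargylic acetate: a copper acetylide (monovalent copper) loses acetate to give a copper allenylidene, whose γ-carbon is attacked by the phenoxide oxygen before protonation. The aprotic solvent and amine base keep oxygen, not ring carbon, as the reacting site; the stereocentre stays racemic.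

Step 4
Reactants: 7 1-{1-[3,5-bis(benzyloxy)phenoxy]prop-2-yn-1-yl}-4-methoxybenzene (racemic)
Product: 8 5,7-bis(benzyloxy)-2-(4-methoxyphenyl)-2H-chromene (racemic)
Conditions: Ph3PAuNTf2 (3 mol %), CH2Cl2, 0 °C → rt, dark
Reagents that add atoms: none
Why: The Ph3PAu cation (monovalent gold, a soft π-acid) binds the terminal alkyne of 7, and the ring A carbon ortho to O1, which is also ortho to one benzyloxy group and para to the other, attacks the terminal alkyne carbon anti to gold; loss of the ring proton restores aromaticity and protodeauration of the vinylgold species releases the C3=C4 alkene and the catalyst. The closest known reaction type is the gold-catalysed intramolecular hydroarylation of aryl propargyl ethers to 2H-chromenes. Ring C is closed in the 6-endo-dig mode as an intramolecular Friedel–Crafts alkenylation that forms the C4–C4a bond. No stereocentre is created; C2 stays racemic as set in step 1 and is erased in step 6. Regioselectivity on ring A needs no control, because the two ortho carbons are equivalent by symmetry. The preference for 6-endo over 5-exo closure follows from the unsubstituted alkyne terminus, which the O1–C2–C3 tether reaches without strain, and from the high nucleophilicity of the doubly activated ortho carbon, which should make cyclization fast at or below room temperature. Selectivity for alkyne activation over heterolysis of the doubly activated C2–O1 bond rests on a phosphine-ligated, weakly oxophilic gold cation with the non-coordinating NTf2 counterion, low loading, low temperature and the absence of protic acid.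

Step 5
Reactants: 8 5,7-bis(benzyloxy)-2-(4-methoxyphenyl)-2H-chromene (racemic)
Product: 9 rac-(2R,3S,4S)-5,7-bis(benzyloxy)-2-(4-methoxyphenyl)chromane-3,4-diol (2,3-trans-3,4-cis)
Conditions: OsO4 (2 mol %), NMO, acetone–H2O, rt
Reagents that add atoms: osmium tetroxide, O=[Os](=O)(=O)=O; N-methylmorpholine N-oxide, C[N+]1([O-])CCOCC1; water, O
Why: Catalytic syn-dihydroxylation with OsO4 and NMO as terminal oxidant; the electron-rich cis-disubstituted C3=C4 bond should react from the face opposite the C2 aryl group (substrate control), setting O3 and O4 cis to each other and trans to the aryl group. All three stereocentres are removed in step 6, so the diastereomer obtained is of no consequence.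

Step 6
Reactants: 9 rac-(2R,3S,4S)-5,7-bis(benzyloxy)-2-(4-methoxyphenyl)chromane-3,4-diol
Product: 11 5,7-bis(benzyloxy)-3-hydroxy-2-(4-methoxyphenyl)-4H-chromen-4-one, via chromane-3,4-dione 10 (not isolated)
Conditions: (COCl)2, DMSO, CH2Cl2, −78 °C; then Et3N, −78 → 0 °C
Reagents that add atoms: none
Why: Double Swern oxidation of a vicinal diol to the 1,2-dione; activated-DMSO oxidations do not cleave the glycol C–C bond. Dione 10 has an acidic C2–H (α to the C3 ketone and benzylic) and should enolize under Et3N to the aromatic 3-hydroxy-4-pyranone, which removes the C2 stereocentre.

Step 7
Reactants: 11 5,7-bis(benzyloxy)-3-hydroxy-2-(4-methoxyphenyl)-4H-chromen-4-one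
Product: 13 sodium 5,7-bis(benzyloxy)-2-(4-methoxyphenyl)-4-oxo-4H-chromen-3-yl sulfate, via pyridinium sulfate salt 12 (not isolated)
Conditions: SO3·pyridine, pyridine, 50 °C; then aq. NaHCO3
Reagents that add atoms: sulfur trioxide pyridine complex, [O-]S(=O)(=O)[n+]1ccccc1; sodium hydrogen carbonate, [Na+].OC([O-])=O
Why: O-sulfation of a hydroxyl with a sulfur trioxide–amine complex; O3–H is the only free hydroxyl of 11, so no site selectivity is required, and the bicarbonate work-up exchanges pyridinium for sodium to give a stable, pyridine-free salt for the hydrogenolysis.

Step 8
Reactants: 13 sodium 5,7-bis(benzyloxy)-2-(4-methoxyphenyl)-4-oxo-4H-chromen-3-yl sulfate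
Product: 15 kaempferide 3-O-sulfate [5,7-dihydroxy-2-(4-methoxyphenyl)-4-oxo-4H-chromen-3-yl hydrogen sulfate], via sodium salt of the debenzylated sulfate 14 (not isolated)
Conditions: H2 (1 atm), 10% Pd/C, THF–MeOH, rt; filter; then HCl (1.0 equiv, aq.), 0 °C, reversed-phase (C18) desalting, lyophilization
Reagents that add atoms: none
Why: Hydrogenolysis of benzyl aryl ethers over zerovalent palladium on carbon under neutral conditions, which the sulfate salt, the aryl methyl ether and the aromatic pyranone should tolerate; one equivalent of cold acid then converts the sodium salt into the hydrogen sulfate as drawn.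

## Compound list

1 | 4-methoxybenzaldehyde | COc1ccc(C=O)cc1 | starting material
2 | ethynylmagnesium bromide | C#C[Mg]Br | starting material
3 | bromomagnesium 1-(4-methoxyphenyl)prop-2-yn-1-olate (racemic) | COc1ccc(C(O[Mg]Br)C#C)cc1 | intermediate (not isolated)
4 | 1-(4-methoxyphenyl)prop-2-yn-1-ol (racemic) | COc1ccc(C(O)C#C)cc1 | intermediate
5 | 1-(4-methoxyphenyl)prop-2-yn-1-yl acetate (racemic) | COc1ccc(C(OC(C)=O)C#C)cc1 | intermediate
6 | 3,5-bis(benzyloxy)phenol | Oc1cc(OCc2ccccc2)cc(OCc2ccccc2)c1 | starting material
7 | 1-{1-[3,5-bis(benzyloxy)phenoxy]prop-2-yn-1-yl}-4-methoxybenzene (racemic) | C#CC(Oc1cc(OCc2ccccc2)cc(OCc2ccccc2)c1)c1ccc(OC)cc1 | intermediate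
8 | 5,7-bis(benzyloxy)-2-(4-methoxyphenyl)-2H-chromene (racemic) | COc1ccc(C2C=Cc3c(OCc4ccccc4)cc(OCc4ccccc4)cc3O2)cc1 | intermediate
9 | rac-(2R,3S,4S)-5,7-bis(benzyloxy)-2-(4-methoxyphenyl)chromane-3,4-diol (one enantiomer drawn) | COc1ccc([C@H]2Oc3cc(OCc4ccccc4)cc(OCc4ccccc4)c3[C@H](O)[C@@H]2O)cc1 | intermediate
10 | 5,7-bis(benzyloxy)-2-(4-methoxyphenyl)chromane-3,4-dione (racemic) | COc1ccc(C2Oc3cc(OCc4ccccc4)cc(OCc4ccccc4)c3C(=O)C2=O)cc1 | intermediate (not isolated)
11 | 5,7-bis(benzyloxy)-3-hydroxy-2-(4-methoxyphenyl)-4H-chromen-4-one | COc1ccc(-c2oc3cc(OCc4ccccc4)cc(OCc4ccccc4)c3c(=O)c2O)cc1 | intermediate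
12 | pyridinium 5,7-bis(benzyloxy)-2-(4-methoxyphenyl)-4-oxo-4H-chromen-3-yl sulfate | COc1ccc(-c2oc3cc(OCc4ccccc4)cc(OCc4ccccc4)c3c(=O)c2OS(=O)(=O)[O-])cc1.c1cc[nH+]cc1 | intermediate (not isolated)
13 | sodium 5,7-bis(benzyloxy)-2-(4-methoxyphenyl)-4-oxo-4H-chromen-3-yl sulfate | COc1ccc(-c2oc3cc(OCc4ccccc4)cc(OCc4ccccc4)c3c(=O)c2OS(=O)(=O)[O-])cc1.[Na+] | intermediate
14 | sodium 5,7-dihydroxy-2-(4-methoxyphenyl)-4-oxo-4H-chromen-3-yl sulfate | COc1ccc(-c2oc3cc(O)cc(O)c3c(=O)c2OS(=O)(=O)[O-])cc1.[Na+] | intermediate (not isolated)
15 | kaempferide 3-O-sulfate, 5,7-dihydroxy-2-(4-methoxyphenyl)-4-oxo-4H-chromen-3-yl hydrogen sulfate | COc1ccc(-c2oc3cc(O)cc(O)c3c(=O)c2OS(=O)(=O)O)cc1 | target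

## Step count and least certain steps

Total step count: 8. Longest linear sequence: 8 steps (1 to 15); phenol 6 enters at step 3.

Step 4 (key step). The most likely failure is heterolysis of the C2–O1 bond, which is propargylic and 4-methoxybenzylic. The gold cation would then act as a σ-Lewis acid; the propargyl unit would migrate from oxygen to ring carbon or the material would oligomerize. Closure in the 5-exo sense to a benzofuran skeleton, and acid-induced decomposition of the electron-rich chromene, are further risks. The fallback sets out from 7 and returns to 8 without a metal, by the thermal aryl propargyl ether Claisen cascade in N,N-diethylaniline at about 190 °C: a [3,3] sigmatropic shift to the ortho carbon, enolization, a 1,5-hydrogen shift and a 6π oxa-electrocyclization. It involves no Lewis acid and forms the same C4–C4a bond, and it makes no new isolable compound (F0).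

Step 3. The ring carbons of 6 are highly nucleophilic, so attack of carbon instead of oxygen on the copper allenylidene (a Friedel–Crafts propargylation) may compete; acetate 5 may also ionize before it reaches copper. The fallback sets out from alcohol 4 and phenol 6 and returns at 7 by a Mitsunobu etherification (PPh3, diisopropyl azodicarboxylate, toluene, 0 °C). It activates the alcohol oxygen instead of generating a metal allenylidene, bypasses acetate 5 and makes no new compound (F0).

Step 6. Activation of the C4 hydroxyl as an alkoxysulfonium ion at a benzylic carbon flanked by three oxygen-bearing ring positions may lead to ionization and elimination or chloride substitution instead of oxidation. The activated sulfoxide may also attack ring A, and the second oxidation may stall at the hydroxy ketone. The fallback sets out from diol 9 and returns at flavonol 11 in two stages that never turn the C4 oxygen into a leaving group. First, the activated benzylic C4 carbinol is dehydrogenated with DDQ in dioxane to the dihydroflavonol rac-(2R,3R)-5,7-bis(benzyloxy)-3-hydroxy-2-(4-methoxyphenyl)chroman-4-one F1. Second, the classical dehydrogenation of a dihydroflavonol with iodine and KOAc in acetic acid gives 11.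

Step 8. Loss of the sulfate by hydrolysis during the final protonation, or stalling of the hydrogenolysis because the salt is poorly soluble, would lower the return. The fallback sets out from flavonol 11 and returns at target 15 with the sulfate masked as a neutral diester. Compound 11 is treated with 2,2,2-trichloroethyl chlorosulfate (Et3N, DMAP, THF) to give 5,7-bis(benzyloxy)-2-(4-methoxyphenyl)-4-oxo-4H-chromen-3-yl 2,2,2-trichloroethyl sulfate F2, which can be purified on silica. Transfer hydrogenolysis (Pd/C, ammonium formate, MeOH) is then expected to remove both benzyl groups and, by reductive β-elimination, the trichloroethyl group, giving ammonium 5,7-dihydroxy-2-(4-methoxyphenyl)-4-oxo-4H-chromen-3-yl sulfate F3. One equivalent of cold aqueous HCl converts F3 into 15.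

## Further compounds

F0 | step 4 | none | none
F0 | step 3 | none | none
F1 | step 6 | rac-(2R,3R)-5,7-bis(benzyloxy)-3-hydroxy-2-(4-methoxyphenyl)chroman-4-one (one enantiomer drawn) | COc1ccc([C@H]2Oc3cc(OCc4ccccc4)cc(OCc4ccccc4)c3C(=O)[C@@H]2O)cc1
F2 | step 8 | 5,7-bis(benzyloxy)-2-(4-methoxyphenyl)-4-oxo-4H-chromen-3-yl 2,2,2-trichloroethyl sulfate | COc1ccc(-c2oc3cc(OCc4ccccc4)cc(OCc4ccccc4)c3c(=O)c2OS(=O)(=O)OCC(Cl)(Cl)Cl)cc1
F3 | step 8 | ammonium 5,7-dihydroxy-2-(4-methoxyphenyl)-4-oxo-4H-chromen-3-yl sulfate | COc1ccc(-c2oc3cc(O)cc(O)c3c(=O)c2OS(=O)(=O)[O-])cc1.[NH4+]
A1 | alternative 1 | methyl (E)-9-(4-methoxyphenyl)-3,5,7-trioxonon-8-enoate | COC(=O)CC(=O)CC(=O)CC(=O)/C=C/c1ccc(OC)cc1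
A2 | alternative 1 | (E)-3-(4-methoxyphenyl)-1-(2,4,6-trihydroxyphenyl)prop-2-en-1-one | COc1ccc(/C=C/C(=O)c2c(O)cc(O)cc2O)cc1
A3 | alternative 1 | kaempferide, 3,5,7-trihydroxy-2-(4-methoxyphenyl)-4H-chromen-4-one | COc1ccc(-c2oc3cc(O)cc(O)c3c(=O)c2O)cc1
A4 | alternative 2 | phloroglucinol | Oc1cc(O)cc(O)c1
A5 | alternative 2 | ethyl 2-(benzyloxy)-3-(4-methoxyphenyl)-3-oxopropanoate (racemic) | CCOC(=O)C(OCc1ccccc1)C(=O)c1ccc(OC)cc1
A6 | alternative 2 | 3-(benzyloxy)-5,7-dihydroxy-2-(4-methoxyphenyl)-4H-chromen-4-one | COc1ccc(-c2oc3cc(O)cc(O)c3c(=O)c2OCc4ccccc4)cc1
A7 | alternative 3 | 3-(4-methoxyphenyl)propiolic acid | COc1ccc(C#CC(=O)O)cc1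
A8 | alternative 3 | 3,5-bis(benzyloxy)-2-(trimethylsilyl)phenyl trifluoromethanesulfonate | C[Si](C)(C)c1c(OCc2ccccc2)cc(OCc2ccccc2)cc1OS(=O)(=O)C(F)(F)F
A9 | alternative 3 | 5,7-bis(benzyloxy)-2-(4-methoxyphenyl)-4H-chromen-4-one | COc1ccc(-c2cc(=O)c3c(OCc4ccccc4)cc(OCc4ccccc4)cc3o2)cc1
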